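The earlier runs and the new flask are simulated for substances that don't exist, noise included.

This closed, stirred vessel holds no second intermediate at the start, so begin your quick number there. The flasks, the readings and the questions stand here:

the same everywhere: starting material 0.80 M
- epsilon: partner 1.1 M; protic impurity 0.16 M; run made earlier
- gamma: partner 1.8 M; protic impurity 0.16 M; run made earlier
- grey: partner 0.800 M; protic impurity 0.160 M; time 3.0 h
- teal: partner 0.800 M; protic impurity 0.160 M; time 1.0 h

| run | time / h | target / % | starting material / % |
|---|---|---|---|
| epsilon | 0.833 | 2 | 49 |
| epsilon | 1.50 | 7 | 34 |
| epsilon | 2.50 | 12 | 28 |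
| epsilon | 3.00 | 19 | 23 |
| gamma | 0.417 | 4 | 69 |
| gamma | 1.00 | 5 | 44 |
| gamma | 2.00 | 17 | 26 |
| gamma | 3.00 | 26 | 23 |

(each reading ± 2 percentage points)

1. the winner by amount of target, in percent of the starting material charged; "neither" if no more than 2 percentage points parts them (grey / teal / neither)
2. how much target is there at the end, in percent of the starting material charged: grey
3. how much target is there at the end, in percent of the starting material charged: teal

- the analysis behind the earlier runs scatters by 2 percentage points, standard deviation
- reactions considered so far: second intermediate -> side product; partner -> second intermediate; starting material <-> open intermediate; starting material + protic impurity -> quenched substrate; open intermediate + second intermediate -> target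

Treat the target step as first order in second intermediate. Take it as growing in proportion to partner and to time, which makes target grow with partner and with time squared. Now scale the last two readings of each run to the partner of grey and teal and to the 3.0 h of grey:

| run | time | target read | scaled |
|---|---|---|---|
| epsilon | 2.50 h | 12 % | 12.6 % |
| epsilon | 3.00 h | 19 % | 13.8 % |
| gamma | 2.00 h | 17 % | 17.0 % |
| gamma | 3.00 h | 26 % | 11.6 % |

Take the mean, 13.7 %, and call it the squared-time yield: the target these readings imply for this partner charge at 3.0 h, with their scatter in it. That is my grey. For teal, multiply by the square of the time ratio, which gives 1.53 %, so grey holds more target than teal.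

Your forecast says grey: grey 14.5 % (range 11 % to 18 %) and teal 2.5 % (range 1 % to 5 %), on the grounds that “Growth is roughly quadratic in early time”. My teal figure is lower than yours, though inside your range.

The flasks give grey as the winner, with grey at 13.5 % and teal at 2.02 %.

    second intermediate → side product (k = 2.60 × 10⁻⁵ s⁻¹)
    partner → second intermediate (k = 2.20 × 10⁻⁴ s⁻¹)
    starting material ⇌ open intermediate (K = 2.10, k = 3.00 × 10⁻⁴ s⁻¹)
    starting material + protic impurity → quenched substrate (k = 1.90 × 10⁻⁴ M⁻¹ s⁻¹)
    open intermediate + second intermediate → target (k = 6.10 × 10⁻⁵ M⁻¹ s⁻¹)

Read teal at the time of grey and it holds 13.5 % instead of 2.02 %, so time is the main reason for the gap. From teal's end to grey's end, open intermediate stands at 49.9 % and then 50.9 %, so over that stretch the target step is pseudo-first-order in second intermediate, which goes from 0.400 M to 0.504 M, a smaller rise than the proportion to time I assumed. Applied to teal, the squared-time yield gives 1.53 % against the 2.02 % found. Applied to the neighbour, grey's flask read at 2.0 h, it gives 6.09 %, and that flask holds 7.55 %.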